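The route rests on cutting the C2–C3 bond of the 3-hydroxy-3-methylglutarate (HMG) unit. C3 carries an oxygen and, through C4, the methyl-ester carbonyl C5. O, C3, C4 and C5, together with the ester oxygen and a pivalaldehyde carbon, are tied into a six-membered 1,3-dioxin-4-one ring whose acetal stereocentre makes the two faces of C3 different. A Mukaiyama–Michael addition of the ketene silyl acetal of the 8'-O-acetate of the complete abscisic skeleton to this (R)-dioxinone forms C2–C3 and sets C3 in one operation. Methanolysis of the temporary acylal ring then releases the methyl ester and the tertiary hydroxyl. The precursor is a per-silylated 8'-acetoxy abscisic alcohol.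

Key step: step 11

Remark on numbering: abscisic locants are primed (C1' carbinol, C2'–C3' ring alkene, C4' ketone, C5' CH2, C6' quaternary carbon, C8' its CH2O, C9' its methyl); HMG is C1 (carbonyl on O8') to C5 (methyl ester carbonyl).
Assumption: (R)-2-tert-butyl-6-methyl-4H-1,3-dioxin-4-one (16) is taken as a purchasable reagent; otherwise it is made by known operations from (R)-3-hydroxybutanoic acid and pivalaldehyde.

Step 1
Reactants: 1 2,6-dimethylphenol
Product: 2 7,9-dimethyl-1,4-dioxaspiro[4.5]deca-6,9-dien-8-one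
Conditions: PhI(OAc)2 (2.1 equiv), ethylene glycol, 0 °C → rt
Reagents that add atoms: ethylene glycol OCCO
Why: Oxidative dearomatisation of the phenol by the λ3-iodane at the only free para position, with double trapping by the diol, should give the symmetric p-quinone monoketal.

Step 2
Reactants: 2 7,9-dimethyl-1,4-dioxaspiro[4.5]deca-6,9-dien-8-one
Product: 4 [(7,9-dimethyl-1,4-dioxaspiro[4.5]deca-6,8-dien-8-yl)oxy]trimethylsilane, via lithium dienolate 3 (not isolated)
Conditions: L-Selectride, THF, −78 °C; TMSCl, Et3N, −78 → 0 °C; pentane, filtration, used crude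
Reagents that add atoms: chlorotrimethylsilane C[Si](C)(C)Cl
Why: Conjugate hydride reduction (1,2-attack is disfavoured by the two α-methyl groups) gives the cross-conjugated enolate regiospecifically, and O-silylation traps it; the substrate is symmetric, so no stereocentre arises.

Step 3
Reactants: 4 [(7,9-dimethyl-1,4-dioxaspiro[4.5]deca-6,8-dien-8-yl)oxy]trimethylsilane
Product: 5 (S)-9-(hydroxymethyl)-7,9-dimethyl-1,4-dioxaspiro[4.5]dec-6-en-8-one
Conditions: aq. HCHO (5 equiv), Sc(OTf)3 (10 mol %), enantiopure 6,6'-bis(1-hydroxy-2,2-dimethylpropyl)-2,2'-bipyridine (12 mol %), DME/H2O 9:1, −20 °C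
Reagents that add atoms: formaldehyde C=O
Why: Catalytic enantioselective aqueous Mukaiyama aldol (hydroxymethylation) of a fully substituted silicon enolate; the chiral Sc–bipyridine complex selects one enantiotopic face of C9 and creates the quaternary centre (C6'), the ligand antipode being the one that delivers (S)-5, to be fixed by correlation in a first run.

Step 4
Reactants: 6 (Z)-3-methylpent-2-en-4-yn-1-ol
Product: 7 (Z)-tert-butyldimethyl[(3-methylpent-2-en-4-yn-1-yl)oxy]silane
Conditions: TBSCl, imidazole, DMF, 0 °C → rt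
Reagents that add atoms: tert-butyldimethylsilyl chloride CC(C)(C)[Si](C)(C)Cl
Why: Standard silylation of the primary alcohol; it keeps the side-chain oxygen distinct from the 8'-OH that is acetylated later.

Step 5
Reactants: 5 (S)-9-(hydroxymethyl)-7,9-dimethyl-1,4-dioxaspiro[4.5]dec-6-en-8-one; 7 (Z)-tert-butyldimethyl[(3-methylpent-2-en-4-yn-1-yl)oxy]silane
Product: 9 (8S,9S)-8-[(Z)-5-(tert-butyldimethylsilyloxy)-3-methylpent-3-en-1-ynyl]-9-(hydroxymethyl)-7,9-dimethyl-1,4-dioxaspiro[4.5]dec-6-en-8-ol, via alkynylmagnesium bromide 8 (not isolated)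
Conditions: 7 (2.5 equiv), EtMgBr (2.4 equiv), THF, 0 °C → rt; then 5, THF/CH2Cl2, −78 → 0 °C; aq. NH4Cl
Reagents that add atoms: none
Why: Alkoxide-directed (chelation-controlled) 1,2-addition of an alkynyl Grignard reagent: magnesium bridges the C9-CH2O alkoxide and the ketone oxygen, which holds CH2O near the carbonyl plane and the C9 methyl pseudo-axial, so the alkyne enters anti to that methyl and the new tertiary OH (C1') ends up trans to CH2OH and cis to the methyl.

Step 6
Reactants: 9 (8S,9S)-8-[(Z)-5-(tert-butyldimethylsilyloxy)-3-methylpent-3-en-1-ynyl]-9-(hydroxymethyl)-7,9-dimethyl-1,4-dioxaspiro[4.5]dec-6-en-8-ol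
Product: 10 (8R,9S)-8-[(1E,3Z)-5-(tert-butyldimethylsilyloxy)-3-methylpenta-1,3-dienyl]-9-(hydroxymethyl)-7,9-dimethyl-1,4-dioxaspiro[4.5]dec-6-en-8-ol
Conditions: Red-Al, THF, 0 °C → rt; Rochelle-salt work-up
Reagents that add atoms: none
Why: Alkoxide-directed trans-hydroalumination of the propargylic alcohol and protonolysis give the E-alkene while the Z-alkene, ketal and silyl ether are untouched; the CIP descriptor at C8 changes without any change at the centre.

Step 7
Reactants: 10 (8R,9S)-8-[(1E,3Z)-5-(tert-butyldimethylsilyloxy)-3-methylpenta-1,3-dienyl]-9-(hydroxymethyl)-7,9-dimethyl-1,4-dioxaspiro[4.5]dec-6-en-8-ol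
Product: 11 [(8R,9S)-8-[(1E,3Z)-5-(tert-butyldimethylsilyloxy)-3-methylpenta-1,3-dienyl]-8-hydroxy-7,9-dimethyl-1,4-dioxaspiro[4.5]dec-6-en-9-yl]methyl acetate
Conditions: Ac2O (1.1 equiv), pyridine, DMAP (cat.), CH2Cl2, 0 °C
Reagents that add atoms: acetic anhydride CC(=O)OC(C)=O
Why: Acylation of the primary 8'-OH in the presence of the hindered tertiary 1'-OH; this installs C1 and C2 of the HMG unit.

Step 8
Reactants: 11 [(8R,9S)-8-[(1E,3Z)-5-(tert-butyldimethylsilyloxy)-3-methylpenta-1,3-dienyl]-8-hydroxy-7,9-dimethyl-1,4-dioxaspiro[4.5]dec-6-en-9-yl]methyl acetate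
Product: 12 [(1S,2R)-2-[(1E,3Z)-5-(tert-butyldimethylsilyloxy)-3-methylpenta-1,3-dienyl]-2-hydroxy-1,3-dimethyl-5-oxocyclohex-3-en-1-yl]methyl acetate
Conditions: PPTS (cat.), acetone/H2O, rt
Reagents that add atoms: water O
Why: Mild hydrolysis of the allylic dioxolane to the enone; with O8' acylated, the oxa-Michael closure onto C2' open to a free 8'-OH cannot occur, and the primary TBS ether survives.

Step 9
Reactants: 12 [(1S,2R)-2-[(1E,3Z)-5-(tert-butyldimethylsilyloxy)-3-methylpenta-1,3-dienyl]-2-hydroxy-1,3-dimethyl-5-oxocyclohex-3-en-1-yl]methyl acetate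
Product: 13 [(1S,2R)-2-[(1E,3Z)-5-(tert-butyldimethylsilyloxy)-3-methylpenta-1,3-dienyl]-1,3-dimethyl-2,5-bis(trimethylsilyloxy)cyclohexa-3,5-dien-1-yl]methyl acetate
Conditions: TMSOTf (2.4 equiv), Et3N (4 equiv), CH2Cl2, −20 → 0 °C; pentane, filtration, used crude
Reagents that add atoms: trimethylsilyl trifluoromethanesulfonate C[Si](C)(C)OS(=O)(=O)C(F)(F)F
Why: Silylation of the tertiary alcohol and kinetic soft enolisation of the enone at C5' to the cross-conjugated 2-silyloxydiene; this masks the ketone against base and against the later Lewis acid, while the acetate is not enolised under these conditions.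

Step 10
Reactants: 13 [(1S,2R)-2-[(1E,3Z)-5-(tert-butyldimethylsilyloxy)-3-methylpenta-1,3-dienyl]-1,3-dimethyl-2,5-bis(trimethylsilyloxy)cyclohexa-3,5-dien-1-yl]methyl acetate
Product: 15 O-tert-butyldimethylsilyl ketene acetal of acetate 13 (8'-O-C(OTBS)=CH2), via lithium ester enolate 14 (not isolated)
Conditions: LDA (1.1 equiv), THF, −78 °C; TBSCl, DMPU, −78 → 0 °C; pentane/ice-cold pH 7 buffer, used crude
Reagents that add atoms: tert-butyldimethylsilyl chloride CC(C)(C)[Si](C)(C)Cl
Why: The acetate CH3 is the only acidic C–H left, so kinetic deprotonation and O-silylation in a dipolar medium give the ketene silyl acetal.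

Step 11
Reactants: 15 O-tert-butyldimethylsilyl ketene acetal of acetate 13; 16 (R)-2-tert-butyl-6-methyl-4H-1,3-dioxin-4-one
Product: 17 tert-butyldimethylsilyl ketene acetal of the (2R,6S)-2-tert-butyl-6-methyl-1,3-dioxan-4-one that carries at C6 the CH2C(=O)O-C8' chain of the tris-silylated abscisic core (full structure in the list)
Conditions: 16 (1.3 equiv), Tf2NH (5 mol %), CH2Cl2, −78 → −40 °C; Et3N quench, concentrated, used crude
Reagents that add atoms: none
Why: Proposed new method: the silyl triflimide formed in situ O-silylates the vinylogous-carbonate carbonyl of 16 to a 4-silyloxy-1,3-dioxinium ion, the acetate-derived ketene silyl acetal of 15 attacks its C6, and silyl transfer back to triflimide closes the cycle and leaves 17; the closest known reactions are silyl-triflate-promoted Mukaiyama–Michael additions of ketene silyl acetals to 4-pyranones and chromones via 4-silyloxypyrylium ions and the organocuprate 1,4-additions to this same dioxinone. No ring is closed. The new quaternary centre (HMG C3) is controlled by the acetal stereocentre C2 of the temporary ring: the nucleophile should enter anti to tert-butyl, the sense known for cuprate addition and hydrogenation of 16, which with (R)-16 corresponds to the (3R) configuration of the target. The step needs attack at C6 rather than at the carbonyl carbon C4, which is expected because a C4 adduct is an ortho-ester-type species that re-ionises whereas C–C bond formation at C6 is irreversible. It also needs the acetate ketene acetal to outrun the ring silyl dienol ether, which its much higher nucleophilicity and the shielding of C5' by the quaternary C6' should secure. The enone is masked as that dienol ether so that it is neither an electrophile nor an enolisable ketone, and −78 °C with catalytic acid should keep the hindered tertiary bis-allylic 1'-OTMS from ionising.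

Step 12
Reactants: 17 tert-butyldimethylsilyl ketene acetal of the dioxanone adduct
Product: 19 1-{[(1S,2R)-2-hydroxy-2-[(1E,3Z)-5-hydroxy-3-methylpenta-1,3-dienyl]-1,3-dimethyl-5-oxocyclohex-3-en-1-yl]methyl} 5-methyl (3R)-3-hydroxy-3-methylpentanedioate, via methyl ester TBS ether 18 (not isolated)
Conditions: K2CO3 (0.3 equiv), MeOH, 0 °C; then NH4F (excess), MeOH, rt
Reagents that add atoms: methanol CO
Why: Methoxide removes the enol and ketene-acetal silyl groups and the TMS ether (the enone returns) and opens the acylal, which is far more electrophilic than the neopentyl-type 8'-ester, to the methyl ester and a hemiacetal that loses pivalaldehyde to unveil the tertiary OH; ammonium fluoride then cleaves the primary TBS ether near neutrality, and no stereocentre is touched.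

Step 13
Reactants: 19 the triol diester
Product: 20 1-{[(1S,2R)-2-hydroxy-1,3-dimethyl-2-[(1E,3Z)-3-methyl-5-oxopenta-1,3-dienyl]-5-oxocyclohex-3-en-1-yl]methyl} 5-methyl (3R)-3-hydroxy-3-methylpentanedioate
Conditions: activated MnO2, CH2Cl2, rt, dark
Reagents that add atoms: none
Why: Chemoselective oxidation of the primary allylic alcohol to the (Z)-enal; both tertiary alcohols are inert and exclusion of light guards the 2Z geometry.

Step 14
Reactants: 20 the (2Z,4E)-dienal
Product: 21 (2Z,4E)-5-[(1R,6S)-1-hydroxy-6-({[(3R)-3-hydroxy-5-methoxy-3-methyl-5-oxopentanoyl]oxy}methyl)-2,6-dimethyl-4-oxocyclohex-2-en-1-yl]-3-methylpenta-2,4-dienoic acid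
Conditions: NaClO2, NaH2PO4, 2-methyl-2-butene, t-BuOH/H2O, 0 °C → rt
Reagents that add atoms: sodium chlorite [Na+].[O-]Cl=O
Why: Pinnick oxidation of the enal to the acid without touching the enone, diene, esters or tertiary alcohols and without double-bond isomerisation.

Compound list
1 | 2,6-dimethylphenol | Cc1cccc(C)c1O | starting material
2 | 7,9-dimethyl-1,4-dioxaspiro[4.5]deca-6,9-dien-8-one (2,6-dimethyl-1,4-benzoquinone 4-ethylene ketal) | CC1=CC2(OCCO2)C=C(C)C1=O | intermediate
3 | lithium 7,9-dimethyl-1,4-dioxaspiro[4.5]deca-6,8-dien-8-olate | [Li]OC1=C(C)CC2(OCCO2)C=C1C | intermediate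
4 | [(7,9-dimethyl-1,4-dioxaspiro[4.5]deca-6,8-dien-8-yl)oxy]trimethylsilane | C[Si](C)(C)OC1=C(C)CC2(OCCO2)C=C1C | intermediate
5 | (S)-9-(hydroxymethyl)-7,9-dimethyl-1,4-dioxaspiro[4.5]dec-6-en-8-one | OC[C@]1(C)CC2(OCCO2)C=C(C)C1=O | intermediate
6 | (Z)-3-methylpent-2-en-4-yn-1-ol | C#C/C(C)=C\CO | starting material
7 | (Z)-tert-butyldimethyl[(3-methylpent-2-en-4-yn-1-yl)oxy]silane | C#C/C(C)=C\CO[Si](C)(C)C(C)(C)C | intermediate
8 | bromomagnesium acetylide of 7 | Br[Mg]C#C/C(C)=C\CO[Si](C)(C)C(C)(C)C | intermediate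
9 | (8S,9S)-8-[(Z)-5-(tert-butyldimethylsilyloxy)-3-methylpent-3-en-1-ynyl]-9-(hydroxymethyl)-7,9-dimethyl-1,4-dioxaspiro[4.5]dec-6-en-8-ol (OH trans to CH2OH) | OC[C@]1(C)CC2(OCCO2)C=C(C)[C@]1(O)C#C/C(C)=C\CO[Si](C)(C)C(C)(C)C | intermediate
10 | (8R,9S)-8-[(1E,3Z)-5-(tert-butyldimethylsilyloxy)-3-methylpenta-1,3-dienyl]-9-(hydroxymethyl)-7,9-dimethyl-1,4-dioxaspiro[4.5]dec-6-en-8-ol | OC[C@]1(C)CC2(OCCO2)C=C(C)[C@]1(O)/C=C/C(C)=C\CO[Si](C)(C)C(C)(C)C | intermediate
11 | [(8R,9S)-8-[(1E,3Z)-5-(tert-butyldimethylsilyloxy)-3-methylpenta-1,3-dienyl]-8-hydroxy-7,9-dimethyl-1,4-dioxaspiro[4.5]dec-6-en-9-yl]methyl acetate | CC(=O)OC[C@]1(C)CC2(OCCO2)C=C(C)[C@]1(O)/C=C/C(C)=C\CO[Si](C)(C)C(C)(C)C | intermediate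
12 | [(1S,2R)-2-[(1E,3Z)-5-(tert-butyldimethylsilyloxy)-3-methylpenta-1,3-dienyl]-2-hydroxy-1,3-dimethyl-5-oxocyclohex-3-en-1-yl]methyl acetate | CC(=O)OC[C@]1(C)CC(=O)C=C(C)[C@]1(O)/C=C/C(C)=C\CO[Si](C)(C)C(C)(C)C | intermediate
13 | [(1S,2R)-2-[(1E,3Z)-5-(tert-butyldimethylsilyloxy)-3-methylpenta-1,3-dienyl]-1,3-dimethyl-2,5-bis(trimethylsilyloxy)cyclohexa-3,5-dien-1-yl]methyl acetate | CC(=O)OC[C@]1(C)C=C(O[Si](C)(C)C)C=C(C)[C@]1(O[Si](C)(C)C)/C=C/C(C)=C\CO[Si](C)(C)C(C)(C)C | intermediate
14 | lithium ester enolate of 13 | [Li]OC(=C)OC[C@]1(C)C=C(O[Si](C)(C)C)C=C(C)[C@]1(O[Si](C)(C)C)/C=C/C(C)=C\CO[Si](C)(C)C(C)(C)C | intermediate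
15 | O-tert-butyldimethylsilyl ketene acetal of 13 (1-alkoxy-1-silyloxyethene on O8'; 1'-OTMS; 4'-OTMS dienol ether; side-chain OTBS) | C=C(O[Si](C)(C)C(C)(C)C)OC[C@]1(C)C=C(O[Si](C)(C)C)C=C(C)[C@]1(O[Si](C)(C)C)/C=C/C(C)=C\CO[Si](C)(C)C(C)(C)C | intermediate
16 | (R)-2-tert-butyl-6-methyl-4H-1,3-dioxin-4-one | CC(C)(C)[C@H]1OC(=O)C=C(C)O1 | starting material
17 | tert-butyldimethylsilyl ketene acetal of the (2R,6S)-2-tert-butyl-6-methyl-1,3-dioxan-4-one bearing at C6 (trans to tert-butyl) the CH2C(=O)O-C8' chain of the tris-silylated abscisic core | CC(C)(C)[C@H]1OC(O[Si](C)(C)C(C)(C)C)=C[C@](C)(CC(=O)OC[C@]2(C)C=C(O[Si](C)(C)C)C=C(C)[C@]2(O[Si](C)(C)C)/C=C/C(C)=C\CO[Si](C)(C)C(C)(C)C)O1 | intermediate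
18 | 1-{[(1S,2R)-2-[(1E,3Z)-5-(tert-butyldimethylsilyloxy)-3-methylpenta-1,3-dienyl]-2-hydroxy-1,3-dimethyl-5-oxocyclohex-3-en-1-yl]methyl} 5-methyl (3R)-3-hydroxy-3-methylpentanedioate | COC(=O)C[C@@](C)(O)CC(=O)OC[C@]1(C)CC(=O)C=C(C)[C@]1(O)/C=C/C(C)=C\CO[Si](C)(C)C(C)(C)C | intermediate
19 | 1-{[(1S,2R)-2-hydroxy-2-[(1E,3Z)-5-hydroxy-3-methylpenta-1,3-dienyl]-1,3-dimethyl-5-oxocyclohex-3-en-1-yl]methyl} 5-methyl (3R)-3-hydroxy-3-methylpentanedioate | COC(=O)C[C@@](C)(O)CC(=O)OC[C@]1(C)CC(=O)C=C(C)[C@]1(O)/C=C/C(C)=C\CO | intermediate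
20 | 1-{[(1S,2R)-2-hydroxy-1,3-dimethyl-2-[(1E,3Z)-3-methyl-5-oxopenta-1,3-dienyl]-5-oxocyclohex-3-en-1-yl]methyl} 5-methyl (3R)-3-hydroxy-3-methylpentanedioate | COC(=O)C[C@@](C)(O)CC(=O)OC[C@]1(C)CC(=O)C=C(C)[C@]1(O)/C=C/C(C)=C\C=O | intermediate
21 | (2Z,4E)-5-[(1R,6S)-1-hydroxy-6-({[(3R)-3-hydroxy-5-methoxy-3-methyl-5-oxopentanoyl]oxy}methyl)-2,6-dimethyl-4-oxocyclohex-2-en-1-yl]-3-methylpenta-2,4-dienoic acid (CNP0274837.1) | COC(=O)C[C@@](C)(O)CC(=O)OC[C@]1(C)CC(=O)C=C(C)[C@]1(O)/C=C/C(C)=C\C(=O)O | target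

Total step count: 14. Longest linear sequence: 13 steps (steps 1–3 and 5–14 from 2,6-dimethylphenol; step 4 is a one-step side branch).

Steps most likely to fail

Step 11 (proposed new method). The ketene silyl acetal may fail to add to the hindered, donor-substituted C6, or may be diverted to the carbonyl carbon of the acylal. The tertiary bis-allylic silyl ether may ionise under the silyl Lewis acid. Facial discrimination by the remote tert-butyl group may be incomplete. The fallback keeps the temporary ring but uses the known organocuprate chemistry of 16 and attaches the abscisic fragment by esterification. It sets out from 16 and from ketal diol 10. Lithium divinylcuprate (THF, −78 °C) adds to C6 of 16 anti to tert-butyl to give (2R,6R)-2-tert-butyl-6-ethenyl-6-methyl-1,3-dioxan-4-one F1. Hydroboration with 9-BBN and perborate work-up gives the primary alcohol (2R,6S)-2-tert-butyl-6-(2-hydroxyethyl)-6-methyl-1,3-dioxan-4-one F2. F2 is oxidised at once (TEMPO, PhI(OAc)2, MeCN/H2O) to 2-[(2R,4S)-2-tert-butyl-4-methyl-6-oxo-1,3-dioxan-4-yl]acetic acid F3. EDC/DMAP esterification of F3 with the primary 8'-OH of 10 gives the dioxanone ester F4. K2CO3 in methanol opens its acylal to the ketal methyl ester F5, and PPTS in wet acetone converts F5 into 18. The route is rejoined at 18, at the ammonium fluoride stage of step 12.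

Step 3. Ionisation of the allylic ketal of the dihydroaromatic silyl dienol ether, leading to aromatisation, or protodesilylation may outrun C–C bond formation, and enantiofacial control at the fully substituted enolate carbon may be insufficient. The fallback replaces catalysis by resolution and sets out from 2. Enolate 3, generated as in step 2, is trapped at −78 °C with monomeric formaldehyde to give racemic 9-(hydroxymethyl)-7,9-dimethyl-1,4-dioxaspiro[4.5]dec-6-en-8-one F6. A lipase-catalysed transesterification with vinyl acetate (Burkholderia cepacia lipase, t-BuOMe, enzyme chosen by screening so that the (R)-alcohol is acylated) is carried past half conversion. The (R)-acetate F7 is removed by chromatography and the unreacted alcohol is (S)-5, where the route is rejoined.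

Step 5. The magnesium aldolate of 5 may lose formaldehyde by retro-aldol cleavage before addition, and facial selectivity may be poor if the alkoxide does not organise the transition state. The fallback uses a neutral chelating ether instead of the free alkoxide and sets out from 5. 4-Methoxybenzyl trichloroacetimidate with catalytic CSA gives the PMB ether of 5, F8. Precomplexation with MgBr2·OEt2 in CH2Cl2 and addition of 8 at −78 °C, under six-membered chelate control with the same facial sense, gives the PMB ether of 9, F9. DDQ in CH2Cl2/pH 7 buffer then returns 9, where the route is rejoined.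

Further compounds
F1 | step 11 | (2R,6R)-2-tert-butyl-6-ethenyl-6-methyl-1,3-dioxan-4-one | CC(C)(C)[C@H]1OC(=O)C[C@](C)(C=C)O1
F2 | step 11 | (2R,6S)-2-tert-butyl-6-(2-hydroxyethyl)-6-methyl-1,3-dioxan-4-one | CC(C)(C)[C@H]1OC(=O)C[C@](C)(CCO)O1
F3 | step 11 | 2-[(2R,4S)-2-tert-butyl-4-methyl-6-oxo-1,3-dioxan-4-yl]acetic acid | CC(C)(C)[C@H]1OC(=O)C[C@](C)(CC(=O)O)O1
F4 | step 11 | [(8R,9S)-8-[(1E,3Z)-5-(tert-butyldimethylsilyloxy)-3-methylpenta-1,3-dienyl]-8-hydroxy-7,9-dimethyl-1,4-dioxaspiro[4.5]dec-6-en-9-yl]methyl 2-[(2R,4S)-2-tert-butyl-4-methyl-6-oxo-1,3-dioxan-4-yl]acetate | CC(C)(C)[C@H]1OC(=O)C[C@](C)(CC(=O)OC[C@]2(C)CC3(OCCO3)C=C(C)[C@]2(O)/C=C/C(C)=C\CO[Si](C)(C)C(C)(C)C)O1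
F5 | step 11 | 1-{[(8R,9S)-8-[(1E,3Z)-5-(tert-butyldimethylsilyloxy)-3-methylpenta-1,3-dienyl]-8-hydroxy-7,9-dimethyl-1,4-dioxaspiro[4.5]dec-6-en-9-yl]methyl} 5-methyl (3R)-3-hydroxy-3-methylpentanedioate | COC(=O)C[C@@](C)(O)CC(=O)OC[C@]1(C)CC2(OCCO2)C=C(C)[C@]1(O)/C=C/C(C)=C\CO[Si](C)(C)C(C)(C)C
F6 | step 3 | rac-9-(hydroxymethyl)-7,9-dimethyl-1,4-dioxaspiro[4.5]dec-6-en-8-one | OCC1(C)CC2(OCCO2)C=C(C)C1=O
F7 | step 3 | [(R)-7,9-dimethyl-8-oxo-1,4-dioxaspiro[4.5]dec-6-en-9-yl]methyl acetate | CC(=O)OC[C@@]1(C)CC2(OCCO2)C=C(C)C1=O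
F8 | step 5 | (S)-9-[(4-methoxybenzyloxy)methyl]-7,9-dimethyl-1,4-dioxaspiro[4.5]dec-6-en-8-one | COc1ccc(COC[C@]2(C)CC3(OCCO3)C=C(C)C2=O)cc1
F9 | step 5 | (8S,9S)-8-[(Z)-5-(tert-butyldimethylsilyloxy)-3-methylpent-3-en-1-ynyl]-9-[(4-methoxybenzyloxy)methyl]-7,9-dimethyl-1,4-dioxaspiro[4.5]dec-6-en-8-ol | COc1ccc(COC[C@]2(C)CC3(OCCO3)C=C(C)[C@]2(O)C#C/C(C)=C\CO[Si](C)(C)C(C)(C)C)cc1
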